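An end share read while substrate is still being consumed belongs to a reaction still under way, so before I trust one I count half-lives of the substrate.

| setting | alpha | beta | zeta | oak | birch | elm | maple |
|---|---|---|---|---|---|---|---|
| substrate | 0.050 M | 0.050 M | 0.050 M | 0.050 M | 0.050 M (fed, over 40 min) | 0.050 M | 0.050 M |
| first nucleophile | 0.80 equiv | 0.80 equiv | 0.80 equiv | 0.800 equiv (fed, over 40 min) | 0.800 equiv | 0.800 equiv (fed, over 40 min) | 0.800 equiv |
| second nucleophile | 3 equiv | 3 equiv | 3 equiv | 3.00 equiv | 3.00 equiv | 3.00 equiv | 3.00 equiv |
| capture agent | 2.5 mM | 1.2 mM | 5 mM | 2.50 mM | 2.50 mM | 2.50 mM | 2.50 mM |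
| temperature | 55 °C | 70 °C | 55 °C | 70 °C | 70 °C |  | 70 °C |
| remark | run made earlier | run made earlier | run made earlier | all else is in the flask from the start; the feed brings no volume worth counting | all else is in the flask from the start; the feed brings no volume worth counting | the addition at 40 °C, then warmed to 70 °C; the feed brings no volume worth counting | everything together at the start |
| time |  |  |  | 1.0 h | 1.0 h | 1.0 h | 1.0 h |

| run | time / min | target / % | other capture product / % | substrate / % |
|---|---|---|---|---|
| alpha | 10.0 | 3 | 1 | 94 |
| alpha | 25.0 | 7 | 1 | 87 |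
| alpha | 50.0 | 9 | 1 | 74 |
| alpha | 120 | 18 | 4 | 47 |
| beta | 5.00 | 9 | 0 | 84 |
| beta | 12.0 | 12 | 0 | 65 |
| beta | 25.0 | 20 | 2 | 42 |
| beta | 60.0 | 26 | 5 | 10 |
| zeta | 15.0 | 3 | 3 | 90 |
| zeta | 40.0 | 10 | 3 | 76 |
| zeta | 80.0 | 14 | 3 | 64 |
| zeta | 120 | 19 | 3 | 45 |

(standard deviation of a reading: 1.5 percentage points)



* the best flask by share of target in target plus other capture product; "all alike" if 1.5 percentage points covers them all (oak / birch / elm / maple / all alike)
* share of target in target plus other capture product at the end, oak
* share of target in target plus other capture product at the end, birch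
* share of target in target plus other capture product at the end, elm
* share of target in target plus other capture product at the end, maple

With 2.5 mM of capture agent, alpha keeps 47% of its substrate at 120 min. With 5 mM, zeta keeps 45%. That gap sits near the scatter of 1.5 percentage points, so I let one half-life serve at each temperature, whatever the agent level.

Beta's last reading, 10% at 60.0 min, gives a half-life of 18.1 min at 70 °C. Alpha gives 110 min at 55 °C, a factor of 6.08. I take the same factor for the equal step down to 40 °C, which makes 672 min.

Elm spends 40 min cold and 20.0 min hot, and I treat the warming as instant. Its count is 1.17 half-lives, which leaves 44.5% of the substrate.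

The weak link is that last reading, where the scatter weighs heavily on a small value. Beta's 42% at 25.0 min carries less scatter for its size than that last reading and gives 20.0 min, the time in which substrate at 70 °C falls to half of itself. The cold half-life becomes 608 min and the count 1.07. I commit to 47.7% of elm's substrate left at the end, so elm's share will be a mid-course reading.

The forecast names birch as best, with oak 80%, birch 88%, elm 87% and maple 84%. Its ground for that choice is “Birch keeps the nucleophile in excess”.

The flasks give elm as best, with oak 80.6%, birch 80.8%, elm 88.8% and maple 85.7%, so birch stands lower than forecast.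

    second nucleophile + open intermediate → other capture product (k = 0.00380 M⁻¹ s⁻¹, Ea = 55.0 kJ mol⁻¹)
    2 first nucleophile → homo dimer (k = 0.0120 M⁻¹ s⁻¹, Ea = 66.0 kJ mol⁻¹)
    open intermediate → solvolysis product (k = 0.00790 s⁻¹, Ea = 87.0 kJ mol⁻¹)
    substrate → open intermediate (k = 6.20 × 10⁻⁴ s⁻¹, Ea = 112 kJ mol⁻¹)
    open intermediate + capture agent → trapped intermediate (k = 0.00160 M⁻¹ s⁻¹, Ea = 81.0 kJ mol⁻¹)
    first nucleophile + open intermediate → target (k = 0.210 M⁻¹ s⁻¹, Ea = 58.0 kJ mol⁻¹)
    (constants at 70 °C)

Elm leads but has not come to rest: 45.9% of its substrate stands at 1.00 h, against my reckoned 47.7%. At 10.0 h its share has fallen to 84.0%. Oak has its substrate in from the start and spends 3.00 half-lives of 20.0 min at 70 °C, which reckons to 12.5% left, and it holds 11%. Oak's share moves from 80.6% to 80.1% at 10.0 h.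

(All runs are simulated from invented constants.)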